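(The runs were computed for an exercise; noise was put on by code.)

in all of them: J 25 mM (held)
- winter: Z 0.096 M; run made earlier
- flask: Z 0.064 M; time 15 d
winter run (percent of the Z charged)

| time / h | Z / % | D / % |
|---|---|---|
| 2.50 | 40.9 | 35.7 |
| 8.00 | 4.3 | 21.5 |
| 12.0 | 1.5 | 11.1 |
| 20.0 | 0 | 6.0 |
| 30.0 | 0 | 4.5 |
| 40.0 | 1.0 | 3.5 |

(scatter of a reading: 0.5 percentage points)
- a species is counted by the Z in it: one G counts as two
- at the start none of Q is dissolved
- steps under discussion: J <-> Q; Z + Q -> D + E; D <-> X; Z + D -> G
- the reaction counts as stopped when no species that holds the Z changes by six tenths of a point or more over the second half of the time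
- which holds at 15 d: what has brought the reaction to rest, or that it has not come to rest (forward and back rates have come level / all of Z has reacted / it is still moving)
- how much of the Z has reacted by 15 d
- how much D there is at 15 d, in percent of the Z charged
- amount of D if the flask were left three thousand times as long, in percent of the Z charged

- The pitfall is to carry the winter tail of D straight across, because the flask holds 0.667 of the winter charge and D is counted as a fraction of the charge.
- I ask first what the end state must be. In the winter run Z falls in a pseudo-first-order way, with a half-life near 1.94 h, which is far shorter than the flask's 15 d. So I expect Z gone from the flask, with 100% reacted.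
- With Z gone, D and X can still stand in a fixed ratio. I read the winter rest level of D as 4.00%, the mean of the last two readings.
- But those two readings differ by 1 percentage point, so is the tail still falling? Their difference has a scatter of 0.71 points, so the gap is 1.41 scatters, and I keep the tail flat.
- A second objection is G, which takes two Z-bearing partners, so I let its share of the charge scale with the charge.
- At 2.50 h of the winter run, 59.1% of Z has reacted, and 23.4% is neither Z nor D, so it is X or G. The split is unknown, so I divide the ratio of those two by 2 and take 19.8% as my estimate of the winter loss share, the fraction of the winter charge ending as G.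
- The flask's D at rest is then the rest level times (one minus the loss share times the charge ratio) over (one minus the loss share), which gives 4.33%. I commit to that for 15 d and for the long time.
- The forecast says forward and back rates have come level, with 100% reacted, D 4.5% and, in the long run, 4.5%. Its ground is “That equilibrium is reached long before 15 d.” Its D stands above mine, and I name Z's exhaustion as the end.

The flask gives all of Z has reacted, with 100% reacted, D 4.90% at 15 d and 4.90% in the long run.

    J ⇌ Q, rate k1*(csat - [Q]) (kL = 23.0 h⁻¹)
    Z + Q → D + E (k = 14.0 M⁻¹ h⁻¹)
    D ⇌ X (K = 17.0, k = 0.280 h⁻¹)
    Z + D → G (k = 1.30 M⁻¹ h⁻¹)

- In the flask, D and X relax with a half-life of 0.0974 d, short against 15 d. The end asked about is still named all of Z has reacted: Z, the limiting reagent, stands at 0%.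
- My 4.33% lies 0.57 points under the flask's D.
- For the neighbour flask with 0.016 M of Z, the loss share gives 4.82%, a rise of 0.49 points over my flask figure.
- The neighbour computes to D 5.38% and G 3.25%, a rise of 0.48 points in D.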